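**Early times.** In the first minutes of the dusk run, Sub, Rgt and Cat share a closed, stirred flask, and Prd appears at 0.00379 M/min, the first reading over its time.

| flask | Sub | Rgt | Cat | time |
|---|---|---|---|---|
| dusk | 0.400 M | 0.800 M | 0.00200 M |  |
| dawn | 0.200 M | 0.600 M | 0.00200 M |  |
| summer | 0.400 M | 0.800 M | 0.00600 M |  |
| autumn | 0.600 M | 0.800 M | 0.00200 M |  |
| noon | 0.830 M | 0.800 M | 0.00200 M | 87 min |

| run | time / min | [Prd] / M |
|---|---|---|
| dusk run | 6.6 | 0.025 |
| dusk run | 20 | 0.057 |
| dusk run | 38 | 0.084 |
| dusk run | 61 | 0.109 |
| dusk run | 87 | 0.117 |
| dawn run | 6.6 | 0.006 |
| dawn run | 20 | 0.033 |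
| dawn run | 38 | 0.048 |
| dawn run | 61 | 0.061 |
| dawn run | 87 | 0.069 |
| summer run | 6.6 | 0.040 |
| summer run | 20 | 0.092 |
| summer run | 38 | 0.140 |
| summer run | 61 | 0.166 |
| summer run | 87 | 0.171 |
| autumn run | 6.6 | 0.028 |
| autumn run | 20 | 0.064 |
| autumn run | 38 | 0.113 |
| autumn run | 61 | 0.137 |
| autumn run | 87 | 0.150 |

(scatter of a reading: 0.003 M)

- Overall: Sub + Rgt -> Prd, with Cat as catalyst.
- Constant volume, constant temperature.
- What is held in complexes is read along with the free species.
- "The second partner" is Rgt.
- An order is taken over about fifteen percent of the charge, up and down.

- how the opening rate goes with [Sub] round the charge of the dusk run: the exponent of the rate at two percent of Sub gone to Prd (one fixed amount of Prd, the same in the runs compared)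
- how the opening rate goes with [Cat] round the charge of the dusk run: the exponent of the rate at two percent of Sub gone to Prd
- Prd in the noon run at 87 min, as a share of the Sub charged

**The middle.** Between 20 min and 38 min the dusk run climbs at 0.00150 M/min, slower than at the opening. The dusk flask is already giving less per minute, and the readings do not yet say why.

**The end.** Between 61 min and 87 min the dusk run gains 3.08 × 10⁻⁴ M/min, which is 8.12% of the opening slope. Yet Prd stands at 29.2% of the Sub charged. So we describe the dusk run by two things: how fast it starts and how long that start lasts.

**The reach.** The autumn run opens at 0.00424 M/min and reads 0.150 M at 87 min, which makes 35.4 min. This is the reach τ, the last Prd reading divided by the opening slope: the minutes of opening rate the flask delivers by that time. The dusk run gives 30.9 min, and we read the two as alike within scatter, since the first autumn reading has a scatter of about 10.7% of its value. Both runs hold the Cat and Rgt of the noon run, so we carry τ there, with no claim for other charges.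

**Our reckoning.** Noon needs its opening rate. The readings at 20 min in the autumn and dusk runs give a loose exponent in Sub of 0.286. Scaling the autumn slope to the noon charge and multiplying by τ gives 19.8% of the Sub charged.

**The forecast.** It gives an order of 0.35 in Sub (range 0.1 to 0.6), an order of 0.47 in Cat (range 0.35 to 0.6), and 21% of the Sub charged for the noon run (range 17% to 25%), a little higher than our figure. Of that last value it says: “This is uncertain, as Sub inhibition is possible.”

**The result.** Round the dusk charge the order is 0.68 in Sub and 0.62 in Cat, both above the forecast's ranges, and the noon run gives 22.9% of the Sub charged, inside its range.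

    2 Cat ⇌ Cat2, settled at all times (1520 /M)
    Cat + Sub + Rgt → Prd + Cat (37.92 /M²/min)
    2 Sub ⇌ Sub2, settled at all times (3.560 /M)
    Prd + Rgt → Sid (0.01962 /M/min)

**Reach again.** The autumn rate 0.0044 M/min, taken at the fixed early amount of Prd and scaled to the noon charge with the order 0.68, an order measured round the dusk charge and stretched here, gives an estimated 0.00547 M/min. Times the autumn τ this estimates 0.193 M, or 23.3% of the Sub charged in the noon run. The order in Sub is held down by the binding of 2 Sub into Sub2: early in the dusk run it is 0.68 with that binding and 1.0 without it.

The readings come from a simulation on assumed constants; the scatter is artificial.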